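**Strategy.** The dihydrofuran ring is cut at C2–C3 and O1–C2. C3, C3a, C7a and O1 of the 2,3-dihydrobenzofuran are a salicylaldehyde in disguise, and C2 with its isopropenyl group is a one-carbon unit supplied by a chiral methallylsulfonium ylide. In one flask the ylide converts an O-silylated 5-acetylsalicylaldehyde into the trans vinyl epoxide, and fluoride-released O1 then closes the five-membered ring on C2, setting C2 and C3. The acetyl group stands in for the C5 ester side chain, because a phenoxide para to a benzylic carboxylate would expel it. Reduction, two acylations and allylic oxidation follow.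

Key step: step 4

Assumption: (2R,5R)-2,5-dimethylthiolane is taken as a purchasable sulfide and its methallyl ylide is assumed to show the facial sense of its benzyl ylide ((S,S)-oxirane); if the induced sense proves opposite, the (2S,5S) sulfide is used in step 3.

Design notes:
- A betaine carrying a free ortho phenoxide can close in two ways that are not stereochemically equivalent. Oxirane formation followed by phenoxide opening inverts C2 twice; direct phenoxide displacement of the sulfide inverts it once. From the anti betaine only the first path gives the trans ring. The phenol is therefore masked as a triisopropylsilyl ether until the oxirane exists; the mask also keeps the acidic phenol from quenching the ylide.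
- With the C5 ester in place, every phenoxide stage would have a carboxylate leaving group at the benzylic position para to O−, a para-quinone-methide precursor. The carbinol also could not be esterified cleanly next to a free phenol. The side chain is therefore carried as the acetyl group, which also distinguishes the two carbinol oxygens of the target.
- The salicylaldehyde precursor of the key step is 3 (used as its silyl ether 4), the sulfonium precursor is 7 and the annulation product is 11.

**Route**

Step 1
Reactants: 1 4'-hydroxyacetophenone
Product: 3 5-acetyl-2-hydroxybenzaldehyde, via Duff aldimine 2 (not isolated)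
Conditions: hexamethylenetetramine (2 equiv), CF3CO2H, 80 °C; then H2O, 2 M HCl, 60 °C
Reagents that add atoms: hexamethylenetetramine, C1N2CN3CN1CN(C2)C3; water, O
Why: Duff formylation, in which the phenol directs the hexamine-derived iminium electrophile to its ortho position (para is blocked by the acetyl group) and acidic hydrolysis of aldiminium 2 releases the aldehyde, the deactivated ring discouraging a second formylation.

Step 2
Reactants: 3 5-acetyl-2-hydroxybenzaldehyde
Product: 4 5-acetyl-2-[(triisopropylsilyl)oxy]benzaldehyde
Conditions: iPr3SiCl, imidazole, DMF, rt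
Reagents that add atoms: triisopropylsilyl chloride, CC(C)[Si](Cl)(C(C)C)C(C)C
Why: Imidazole-promoted silylation of an acidic phenol gives a bulky aryl silyl ether that should survive the basic ylide stage, resist O-to-O silyl migration and be cleaved by fluoride on demand.

Step 3
Reactants: 5 (2R,5R)-2,5-dimethylthiolane; 6 3-bromo-2-methylpropene
Product: 7 (2R,5R)-2,5-dimethyl-1-(2-methylprop-2-en-1-yl)thiolan-1-ium tetrafluoroborate
Conditions: AgBF4, CH2Cl2, rt, dark; filter, crystallise from CH2Cl2/Et2O
Reagents that add atoms: silver tetrafluoroborate, [Ag+].F[B-](F)(F)F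
Why: S-alkylation of a dialkyl sulfide by an allylic bromide is driven by precipitation of AgBr, and because the sulfide is twofold symmetric its lone pairs are equivalent, so one sulfonium salt without a sulfur stereocentre should form.

Step 4
Reactants: 4 5-acetyl-2-[(triisopropylsilyl)oxy]benzaldehyde; 7 (2R,5R)-2,5-dimethyl-1-(2-methylprop-2-en-1-yl)thiolan-1-ium tetrafluoroborate
Product: 11 1-[(2R,3S)-3-hydroxy-2-(prop-1-en-2-yl)-2,3-dihydro-1-benzofuran-5-yl]ethan-1-one, via sulfonium ylide 8 (not isolated), via silyl vinyl epoxide 9 (not isolated), via epoxy phenoxide 10 (not isolated)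
Conditions: 7 (1.3 equiv), KN(SiMe3)2 (1.2 equiv), THF, −78 °C; 4, −78 to 0 °C; then Bu4NF (1.5 equiv), 0 to 40 °C; AcOH quench
Reagents that add atoms: none
Why: Proposed new method: deprotonation of 7 gives allylic ylide 8, whose carbanion carbon adds to the formyl group of 4 to an anti betaine that collapses by 3-exo-tet displacement of the sulfide to trans vinyl epoxide 9, as in the known asymmetric epoxidation of aryl aldehydes with chiral benzylic and allylic sulfonium ylides; fluoride then frees phenoxide 10, which opens the oxirane at its allylic carbon in the same flask, the closest precedents being formal [4+1] annulations of salicylaldehydes with carbonyl-stabilised sulfonium ylides and phenoxide openings of activated epoxides. The dihydrofuran ring closes in a 5-endo epoxide-opening mode (SN2 at C2, both oxirane carbons ending in the new ring, helped by the adjacent isopropenyl π system), attack at C3 being excluded because it would need a four-membered ring. C3 is set in the addition, where the twofold-symmetric trans-2,5-dimethylthiolanium unit leaves one ylide face open and is expected to give the (2S,3S)-oxirane; C2 is set by anti-betaine formation (trans oxirane) and then inverted by the phenoxide, so that trans-(2S,3S)-9 maps onto trans-(2R,3S)-11. The step needs aldehyde-face selectivity, anti over syn betaine, and closure through the oxirane only; the silyl mask secures the last point, since a free phenoxide could displace the sulfide from the anti betaine directly (5-exo-tet, one inversion at C2) and give the cis ring. The 5-acetyl group should be inert to the ylide at low temperature, leaves no leaving group at the benzylic position para to the phenoxide and tempers quinone-methide ionisation of the benzylic C–O bond.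

Step 5
Reactants: 11 1-[(2R,3S)-3-hydroxy-2-(prop-1-en-2-yl)-2,3-dihydro-1-benzofuran-5-yl]ethan-1-one
Product: 12 (2R,3S)-5-acetyl-2-(prop-1-en-2-yl)-2,3-dihydro-1-benzofuran-3-yl 3-methylbutanoate
Conditions: (Me2CHCH2CO)2O, Et3N, DMAP (cat.), CH2Cl2, 0 °C to rt
Reagents that add atoms: 3-methylbutanoic anhydride, CC(C)CC(=O)OC(=O)CC(C)C
Why: DMAP-catalysed acylation of the only hydroxyl group leaves the C3–O bond intact, so configuration is retained, and placing it before ketone reduction keeps the two carbinol oxygens of the target distinct.

Step 6
Reactants: 12 (2R,3S)-5-acetyl-2-(prop-1-en-2-yl)-2,3-dihydro-1-benzofuran-3-yl 3-methylbutanoate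
Product: 13 (2R,3S)-5-[(1R)-1-hydroxyethyl]-2-(prop-1-en-2-yl)-2,3-dihydro-1-benzofuran-3-yl 3-methylbutanoate
Conditions: RuCl[(R,R)-TsDPEN](p-cymene) (1 mol %), HCO2H/Et3N (5:2), EtOAc, 30 °C
Reagents that add atoms: none
Why: Noyori-type asymmetric transfer hydrogenation of an aryl methyl ketone, in which the (R,R)-diamine complex should deliver hydride through its six-membered outer-sphere transition state to the face giving the (1R)-carbinol under catalyst control, while the esters and the isolated 1,1-disubstituted alkene are not reduced.

Step 7
Reactants: 13 (2R,3S)-5-[(1R)-1-hydroxyethyl]-2-(prop-1-en-2-yl)-2,3-dihydro-1-benzofuran-3-yl 3-methylbutanoate; 14 (R)-2-methylbutanoic acid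
Product: 15 (1R)-1-[(2R,3S)-3-[(3-methylbutanoyl)oxy]-2-(prop-1-en-2-yl)-2,3-dihydro-1-benzofuran-5-yl]ethyl (2R)-2-methylbutanoate
Conditions: EDC·HCl (1.5 equiv), DMAP (0.2 equiv), CH2Cl2, 0 °C to rt
Reagents that add atoms: none
Why: Steglich esterification transfers the acyl group to oxygen without touching the carbinol centre, and low temperature with substoichiometric DMAP should keep the α-centre of the alkyl-branched acid from epimerising.

Step 8
Reactants: 15 (1R)-1-[(2R,3S)-3-[(3-methylbutanoyl)oxy]-2-(prop-1-en-2-yl)-2,3-dihydro-1-benzofuran-5-yl]ethyl (2R)-2-methylbutanoate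
Product: 16 (1R)-1-[(2R,3S)-2-(3-hydroxyprop-1-en-2-yl)-3-[(3-methylbutanoyl)oxy]-2,3-dihydro-1-benzofuran-5-yl]ethyl (2R)-2-methylbutanoate
Conditions: SeO2 (0.5 equiv), t-BuOOH (2.5 equiv), CH2Cl2, 0 °C to rt
Reagents that add atoms: selenium dioxide, O=[Se]=O; tert-butyl hydroperoxide, CC(C)(C)OO
Why: Riley allylic oxidation in its catalytic hydroperoxide variant, in which an ene reaction at the isopropenyl group and a [2,3]-sigmatropic shift should place oxygen on the methyl carbon and restore the 1,1-disubstituted alkene, the methyl hydrogens being preferred over the hindered, oxygen-deactivated C2–H and the mild temperature sparing the elimination-prone C3 ester.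

Step 9
Reactants: 16 (1R)-1-[(2R,3S)-2-(3-hydroxyprop-1-en-2-yl)-3-[(3-methylbutanoyl)oxy]-2,3-dihydro-1-benzofuran-5-yl]ethyl (2R)-2-methylbutanoate
Product: 17 (1R)-1-[(2R,3S)-3-[(3-methylbutanoyl)oxy]-2-(3-oxoprop-1-en-2-yl)-2,3-dihydro-1-benzofuran-5-yl]ethyl (2R)-2-methylbutanoate
Conditions: MnO2 (activated, excess), CH2Cl2, rt
Reagents that add atoms: none
Why: Heterogeneous MnO2 oxidation is selective for allylic alcohols and neutral, so the 2-substituted acrolein should form without ester cleavage, elimination or change at any stereocentre (any enal already formed in step 8 passes through unchanged).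

**Compound list**

1 | 4'-hydroxyacetophenone | CC(=O)c1ccc(O)cc1 | starting material
2 | 5-acetyl-2-hydroxybenzaldehyde imine (Duff aldimine, drawn N-unsubstituted; in the flask N-protonated and bound to hexamine fragments) | CC(=O)c1ccc(O)c(C=N)c1 | intermediate (not isolated)
3 | 5-acetyl-2-hydroxybenzaldehyde | CC(=O)c1ccc(O)c(C=O)c1 | intermediate
4 | 5-acetyl-2-[(triisopropylsilyl)oxy]benzaldehyde | CC(=O)c1ccc(O[Si](C(C)C)(C(C)C)C(C)C)c(C=O)c1 | intermediate
5 | (2R,5R)-2,5-dimethylthiolane | C[C@@H]1CC[C@@H](C)S1 | starting material
6 | 3-bromo-2-methylpropene | C=C(C)CBr | starting material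
7 | (2R,5R)-2,5-dimethyl-1-(2-methylprop-2-en-1-yl)thiolan-1-ium tetrafluoroborate | C[C@@H]1CC[C@@H](C)[S+]1CC(C)=C.F[B-](F)(F)F | intermediate
8 | (2R,5R)-2,5-dimethylthiolan-1-ium-1-yl 2-methylallylide (sulfonium ylide) | C[C@@H]1CC[C@@H](C)[S+]1[CH-]C(C)=C | intermediate (not isolated)
9 | 1-{3-[(2S,3S)-3-(prop-1-en-2-yl)oxiran-2-yl]-4-[(triisopropylsilyl)oxy]phenyl}ethan-1-one | CC(=O)c1ccc(O[Si](C(C)C)(C(C)C)C(C)C)c(c1)[C@@H]1O[C@H]1C(C)=C | intermediate (not isolated)
10 | tetrabutylammonium 4-acetyl-2-[(2S,3S)-3-(prop-1-en-2-yl)oxiran-2-yl]phenolate | CCCC[N+](CCCC)(CCCC)CCCC.CC(=O)c1ccc([O-])c(c1)[C@@H]1O[C@H]1C(C)=C | intermediate (not isolated)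
11 | 1-[(2R,3S)-3-hydroxy-2-(prop-1-en-2-yl)-2,3-dihydro-1-benzofuran-5-yl]ethan-1-one | C=C(C)[C@H]1Oc2ccc(C(C)=O)cc2[C@@H]1O | intermediate
12 | (2R,3S)-5-acetyl-2-(prop-1-en-2-yl)-2,3-dihydro-1-benzofuran-3-yl 3-methylbutanoate | C=C(C)[C@H]1Oc2ccc(C(C)=O)cc2[C@@H]1OC(=O)CC(C)C | intermediate
13 | (2R,3S)-5-[(1R)-1-hydroxyethyl]-2-(prop-1-en-2-yl)-2,3-dihydro-1-benzofuran-3-yl 3-methylbutanoate | C=C(C)[C@H]1Oc2ccc([C@@H](C)O)cc2[C@@H]1OC(=O)CC(C)C | intermediate
14 | (R)-2-methylbutanoic acid | CC[C@@H](C)C(=O)O | starting material
15 | (1R)-1-[(2R,3S)-3-[(3-methylbutanoyl)oxy]-2-(prop-1-en-2-yl)-2,3-dihydro-1-benzofuran-5-yl]ethyl (2R)-2-methylbutanoate | C=C(C)[C@H]1Oc2ccc([C@@H](C)OC(=O)[C@H](C)CC)cc2[C@@H]1OC(=O)CC(C)C | intermediate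
16 | (1R)-1-[(2R,3S)-2-(3-hydroxyprop-1-en-2-yl)-3-[(3-methylbutanoyl)oxy]-2,3-dihydro-1-benzofuran-5-yl]ethyl (2R)-2-methylbutanoate | C=C(CO)[C@H]1Oc2ccc([C@@H](C)OC(=O)[C@H](C)CC)cc2[C@@H]1OC(=O)CC(C)C | intermediate
17 | (1R)-1-[(2R,3S)-3-[(3-methylbutanoyl)oxy]-2-(3-oxoprop-1-en-2-yl)-2,3-dihydro-1-benzofuran-5-yl]ethyl (2R)-2-methylbutanoate | C=C(C=O)[C@H]1Oc2ccc([C@@H](C)OC(=O)[C@H](C)CC)cc2[C@@H]1OC(=O)CC(C)C | target

**Step count**

Total: 9 steps. Longest linear sequence: 8 steps (steps 1, 2, 4, 5, 6, 7, 8, 9, from 1 to 17); step 3 is a one-step branch that makes 7.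

**Three steps most likely to fail**

Step 4. What may go wrong is stereochemical leakage while the C2–C3 bond forms: part of the addition may run through the syn betaine (cis oxirane, hence cis ring), or the thiolanium unit may discriminate the aldehyde faces incompletely. A slow, strained oxirane opening would also give the benzylic C–O bond time to ionise. The fallback uses known reactions only and sets out from 4. A Horner–Wadsworth–Emmons olefination with diethyl (2-methylallyl)phosphonate and LiN(SiMe3)2 in THF (−78 °C to rt) should give the (E)-diene 1-{3-[(1E)-3-methylbuta-1,3-dien-1-yl]-4-[(triisopropylsilyl)oxy]phenyl}ethan-1-one F1. Shi epoxidation of F1 follows, with the L-fructose-derived ketone catalyst (1,2:4,5-di-O-isopropylidene-β-L-erythro-2,3-hexodiulo-2,6-pyranose), KHSO5 (as 2KHSO5·KHSO4·K2SO4) and K2CO3 buffer in MeCN/dimethoxymethane/H2O at 0 °C. It is expected to oxidise only the trans-disubstituted styrenyl double bond, since the 1,1-disubstituted terminus is a poor substrate for this catalyst, and to give the (2S,3S)-oxirane. That oxirane is compound 9, now with its configuration set by the ketone catalyst and its trans geometry inherited from the (E)-alkene. The route is rejoined at 9, which is taken through the fluoride stage of step 4 to 11.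

Step 8. What may go wrong is that the ene step abstracts the C2–H instead of a methyl hydrogen, or that selenous acid assists ionisation of the C3 acyloxy group, followed by aromatisation to the benzofuran. The fallback sets out from 15. Ene-type chlorination with HOCl, generated from Ca(OCl)2 and solid CO2 in CH2Cl2/H2O at 0 °C with the hypochlorite as limiting reagent to spare the arene, should give the allylic chloride (1R)-1-[(2R,3S)-2-(3-chloroprop-1-en-2-yl)-3-[(3-methylbutanoyl)oxy]-2,3-dihydro-1-benzofuran-5-yl]ethyl (2R)-2-methylbutanoate F2. Kornblum-type oxidation of F2 with trimethylamine N-oxide in DMSO at rt should then convert the CH2Cl group directly into the aldehyde. The route is rejoined at the target 17; compound 16 and step 9 are bypassed.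

Step 6. What may go wrong is sluggish hydride transfer to the electron-rich (para-alkoxy) aryl ketone with incomplete face selection, and formic-acid-promoted ionisation of the para-alkoxybenzylic carbinol once it has formed, which would erode C1′. The fallback sets out from 12. A Corey–Bakshi–Shibata reduction with (S)-1-methyl-3,3-diphenyltetrahydro-1H,3H-pyrrolo[1,2-c][1,3,2]oxazaborole (0.2 equiv) and catecholborane in toluene at −78 °C replaces metal-catalysed hydrogen transfer in an acidic medium by boron-organised hydride delivery in an aprotic, non-acidic one. Catecholborane should leave the alkene alone. The route is rejoined at 13, and this fallback makes no compound outside the list, F0.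

**Further compounds**

F1 | step 4 | 1-{3-[(1E)-3-methylbuta-1,3-dien-1-yl]-4-[(triisopropylsilyl)oxy]phenyl}ethan-1-one | CC(=O)c1ccc(O[Si](C(C)C)(C(C)C)C(C)C)c(/C=C/C(C)=C)c1
F2 | step 8 | (1R)-1-[(2R,3S)-2-(3-chloroprop-1-en-2-yl)-3-[(3-methylbutanoyl)oxy]-2,3-dihydro-1-benzofuran-5-yl]ethyl (2R)-2-methylbutanoate | C=C(CCl)[C@H]1Oc2ccc([C@@H](C)OC(=O)[C@H](C)CC)cc2[C@@H]1OC(=O)CC(C)C
F0 | step 6 | none | none
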